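Ring A is disconnected at its homoallylic bromide: the sequence C(Me)=CH–CH2–CHBr beside the gem-dimethyl carbon is what bromide capture of a 2-methylbicyclo[3.1.0]hex-2-yl cation delivers. In one operation the key step cuts the bond shared by a cyclopropane and a spiro-fused cyclopentane, so enlarging the five-membered ring to the cyclohexene, placing the trisubstituted alkene and installing the neopentyl secondary bromide with inversion. Its precursor is a tertiary cyclopropyl carbinol already carrying the finished ring B, whose trans bromo chloro pair is relayed from the spiro carbon through a bromolactone bridging the 1,4 positions; the spiro centre itself comes from an enantioselective Diels–Alder reaction.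

Key step: step 11

Assumption: the (R)-configured oxazaborolidinium salt (step 3) and the (S,S)-configured bis(oxazoline) ligand (step 9) are taken as the matched antipodes; each sense of induction is to be confirmed (anomalous-dispersion X-ray analysis of lactone 8 and of ketone 14) and the mirror-image catalyst used if it proves reversed.

Step 1
Reactants: 1 methyl 3,3-dimethylpent-4-enoate
Product: 2 3,3-dimethylpent-4-enal
Conditions: iBu2AlH (1.05 equiv), CH2Cl2, −78 °C; MeOH, then aq. potassium sodium tartrate
Reagents that add atoms: none
Why: Partial ester reduction, in which the aluminium hemiacetal formed from one hydride is stable at −78 °C and collapses to the aldehyde only on work-up, the terminal alkene being inert to iBu2AlH at this temperature.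

Step 2
Reactants: 2 3,3-dimethylpent-4-enal, 3 formaldehyde (37% aqueous)
Product: 4 3,3-dimethyl-2-methylidenepent-4-enal
Conditions: pyrrolidine (10 mol%), propionic acid (10 mol%), iPrOH, 45 °C
Reagents that add atoms: none
Why: Amine-catalysed Mannich-type α-methylenation, in which the enamine of the only enolisable position adds to the formaldehyde-derived iminium ion and the amine is then eliminated, the quaternary β-carbon blocking double-bond migration.

Step 3
Reactants: 4 3,3-dimethyl-2-methylidenepent-4-enal, 5 isoprene
Product: 6 (R)-4-methyl-1-(2-methylbut-3-en-2-yl)cyclohex-3-ene-1-carbaldehyde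
Conditions: isoprene (5 equiv), (R)-3,3-diphenyl-1-(2-methylphenyl)tetrahydro-1H,3H-pyrrolo[1,2-c][1,3,2]oxazaborole·HNTf2 (20 mol%), CH2Cl2, −78 to −20 °C
Reagents that add atoms: none
Why: Enantioselective Diels–Alder reaction, in which the cationic oxazaborolidine binds the s-trans enal through its carbonyl oxygen and a formyl C–H···O contact, shields one face and lets the larger terminal coefficient of isoprene bond to the enal β-carbon (para adduct), so the quaternary (R) centre is set by the catalyst.

Step 4
Reactants: 6 (R)-4-methyl-1-(2-methylbut-3-en-2-yl)cyclohex-3-ene-1-carbaldehyde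
Product: 7 (R)-4-methyl-1-(2-methylbut-3-en-2-yl)cyclohex-3-ene-1-carboxylic acid
Conditions: NaClO2, NaH2PO4, 2-methylbut-2-ene (10 equiv), tBuOH/H2O, 0 °C to rt
Reagents that add atoms: sodium chlorite, [Na+].[O-]Cl=O
Why: Pinnick oxidation, in which chlorous acid oxidises the hindered, non-epimerisable aldehyde while the excess 2-methylbut-2-ene consumes HOCl before it can attack the ring alkene or the vinyl group.

Step 5
Reactants: 7 (R)-4-methyl-1-(2-methylbut-3-en-2-yl)cyclohex-3-ene-1-carboxylic acid
Product: 8 (1S,4R,6S)-6-bromo-1-methyl-4-(2-methylbut-3-en-2-yl)-2-oxabicyclo[2.2.2]octan-3-one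
Conditions: N-bromosuccinimide (1.05 equiv), MeCN, 0 °C, dark; recrystallisation
Reagents that add atoms: N-bromosuccinimide, O=C1CCC(=O)N1Br
Why: Bromolactonisation, in which the bromonium ion of the electron-rich ring alkene is trapped only when it lies anti to the carboxyl group, oxygen attacking the methyl-bearing carbon (Markovnikov) through a boat, so that C–O is syn to the carbonyl bridge and C–Br trans to it, both dictated by the quaternary centre, while the vinyl group cannot lactonise to a favourable ring and recrystallisation removes any γ-lactone regioisomer and raises enantiopurity.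

Step 6
Reactants: 8 (1S,4R,6S)-6-bromo-1-methyl-4-(2-methylbut-3-en-2-yl)-2-oxabicyclo[2.2.2]octan-3-one
Product: 10 (1R,3S,4S)-3-bromo-4-chloro-4-methyl-1-(2-methylbut-3-en-2-yl)cyclohexane-1-carboxylic acid, via acyloxydichloroborane 9 (not isolated)
Conditions: BCl3 (1.5 equiv), CH2Cl2, −78 to −30 °C; ice water
Reagents that add atoms: boron trichloride, ClB(Cl)Cl
Why: Lewis acid cleavage of the alkyl–oxygen bond of a tertiary lactone, in which BCl3 on the carbonyl oxygen lets the tertiary C–O bond ionise inside a contact ion pair held in the boat of the bicycle, the bromine on the opposite face bridging from the rear, and chloride passes from the acyloxytrichloroborate to the tertiary carbon on the face the oxygen has just left, so chlorine replaces oxygen with retention, the CHBr centre is untouched and the product relaxes to the diequatorial dihalide, which no longer ionises at low temperature.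

Step 7
Reactants: 10 (1R,3S,4S)-3-bromo-4-chloro-4-methyl-1-(2-methylbut-3-en-2-yl)cyclohexane-1-carboxylic acid
Product: 11 (1R,3S,4S)-3-bromo-4-chloro-4-methyl-1-(2-methylbut-3-en-2-yl)cyclohexane-1-carbonyl chloride
Conditions: (COCl)2 (1.5 equiv), DMF (cat.), CH2Cl2, 0 °C to rt; evaporate, use crude
Reagents that add atoms: oxalyl chloride, O=C(Cl)C(=O)Cl
Why: Acid chloride formation through the Vilsmeier chloroiminium salt under cold, neutral conditions, the acid having no α-hydrogen (no ketene) and the alkyl halides and vinyl group being inert.

Step 8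
Reactants: 11 (1R,3S,4S)-3-bromo-4-chloro-4-methyl-1-(2-methylbut-3-en-2-yl)cyclohexane-1-carbonyl chloride, 12 trimethylsilyldiazomethane
Product: 13 1-[(1R,3S,4S)-3-bromo-4-chloro-4-methyl-1-(2-methylbut-3-en-2-yl)cyclohexyl]-2-diazoethan-1-one
Conditions: TMSCHN2 (2.5 equiv, 2 M in hexanes), MeCN/THF 1:1, 0 °C to rt
Reagents that add atoms: none
Why: Arndt–Eistert-type diazoketone synthesis, in which the diazo carbon is acylated and the resulting diazonium ion loses silicon to chloride, the excess reagent compensating for the slow reaction of the hindered acyl chloride.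

Step 9
Reactants: 13 1-[(1R,3S,4S)-3-bromo-4-chloro-4-methyl-1-(2-methylbut-3-en-2-yl)cyclohexyl]-2-diazoethan-1-one
Product: 14 (1S,3R,5R,3'S,4'S)-3'-bromo-4'-chloro-4,4,4'-trimethylspiro[bicyclo[3.1.0]hexane-3,1'-cyclohexan]-2-one
Conditions: (CuOTf)2·C6H6 (5 mol%), (S,S)-2,2'-(propane-2,2-diyl)bis(4-tert-butyl-4,5-dihydrooxazole) (6 mol%), CH2Cl2, 25 to 40 °C, slow addition of 13
Reagents that add atoms: none
Why: Intramolecular carbenoid cyclopropanation, in which the copper carbene adds to the tethered vinyl group (five-membered closure helped by the two adjacent quaternary carbons, cis ring fusion obligatory) and the chiral ligand selects the alkene face that places the cyclopropane CH2 beside the ring-B CH2 adjoining CHBr, copper being chosen to suppress C–H insertion into ring B and the minor diastereomer being removed by chromatography.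

Step 10
Reactants: 14 (1S,3R,5R,3'S,4'S)-3'-bromo-4'-chloro-4,4,4'-trimethylspiro[bicyclo[3.1.0]hexane-3,1'-cyclohexan]-2-one, 15 methylmagnesium bromide
Product: 16 (1S,2S,3R,5R,3'S,4'S)-3'-bromo-4'-chloro-2,4,4,4'-tetramethylspiro[bicyclo[3.1.0]hexane-3,1'-cyclohexan]-2-ol
Conditions: MeMgBr (2 equiv), anhydrous CeCl3 (2 equiv), THF, −78 °C; aq. NH4Cl
Reagents that add atoms: none
Why: CeCl3-promoted Grignard 1,2-addition to a hindered, poorly enolisable ketone at a temperature where the alkyl halides are inert, the methyl group expected to enter anti to the cyclopropane methylene although the carbinol configuration is erased in the next step.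

Step 11
Reactants: 16 (1S,2S,3R,5R,3'S,4'S)-3'-bromo-4'-chloro-2,4,4,4'-tetramethylspiro[bicyclo[3.1.0]hexane-3,1'-cyclohexan]-2-ol
Product: 18 (4R,6S,8S,9S)-4,8-dibromo-9-chloro-1,5,5,9-tetramethylspiro[5.5]undec-1-ene (CNP0126187.2), via cyclopropylcarbinyl cation 17 (not isolated)
Conditions: anhydrous HBr (1.05 equiv, ca. 1 M in CH2Cl2), CH2Cl2, −78 to −40 °C; cold aq. NaHCO3
Reagents that add atoms: hydrogen bromide, Br
Why: Proposed new method: protonation and loss of water give the tertiary 2-methylbicyclo[3.1.0]hex-2-yl cation 17, whose charge is shared with the two distal cyclopropane carbons, and bromide attacks the secondary neopentyl cyclopropane carbon from the side opposite the bond it shares with the five-membered ring, so that this bond breaks, C–Br forms there and the ring alkene appears at the methyl-bearing carbon (cyclopropylcarbinyl-to-homoallyl rearrangement). The closest known reaction types are the acid opening of thujane-type bicyclo[3.1.0]hex-2-yl cations to cyclohex-3-enyl products, the conversion of 3,5-cyclosteroids into 3β-halo-5-enes and the Julia conversion of cyclopropyl carbinols into homoallylic bromides, none of them shown on a spiro-fused, neopentyl-flanked case. No ring is closed: the zero-atom bridge of the bicyclo[3.1.0]hexane is cut and the five-membered ring thereby grows into the six-membered ring A. The one new stereocentre, CHBr of ring A (R), is controlled by the cyclopropane configuration of 16, the C–C bond being replaced by C–Br with inversion. The step needs cleavage of the shared bond and not the outer one, which is secured by better charge stabilisation at the secondary than at the primary cyclopropane carbon, by release of bicyclic strain and by reversible capture at the tertiary centre, which drains material into the secondary bromide that does not re-ionise. The tertiary carbinol ionises far faster than the diequatorial β-bromo tertiary chloride of ring B, and one equivalent of acid at low temperature spares the new alkene.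

Compound list
1 | methyl 3,3-dimethylpent-4-enoate | COC(=O)CC(C)(C)C=C | starting material
2 | 3,3-dimethylpent-4-enal | O=CCC(C)(C)C=C | intermediate
3 | formaldehyde | C=O | starting material
4 | 3,3-dimethyl-2-methylidenepent-4-enal | C=CC(C)(C)C(=C)C=O | intermediate
5 | isoprene (2-methylbuta-1,3-diene) | C=CC(C)=C | starting material
6 | (R)-4-methyl-1-(2-methylbut-3-en-2-yl)cyclohex-3-ene-1-carbaldehyde | O=C[C@]1(C(C)(C)C=C)CCC(C)=CC1 | intermediate
7 | (R)-4-methyl-1-(2-methylbut-3-en-2-yl)cyclohex-3-ene-1-carboxylic acid | OC(=O)[C@]1(C(C)(C)C=C)CCC(C)=CC1 | intermediate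
8 | (1S,4R,6S)-6-bromo-1-methyl-4-(2-methylbut-3-en-2-yl)-2-oxabicyclo[2.2.2]octan-3-one (oxygen syn to the carbonyl bridge, bromine trans to oxygen) | O=C1O[C@@]2(C)CC[C@]1(C(C)(C)C=C)C[C@@H]2Br | intermediate
9 | acyloxydichloroborane of acid 10 (dichloroboryl (1R,3S,4S)-3-bromo-4-chloro-4-methyl-1-(2-methylbut-3-en-2-yl)cyclohexane-1-carboxylate) | O=C(OB(Cl)Cl)[C@]1(C(C)(C)C=C)CC[C@](C)(Cl)[C@@H](Br)C1 | intermediate (not isolated)
10 | (1R,3S,4S)-3-bromo-4-chloro-4-methyl-1-(2-methylbut-3-en-2-yl)cyclohexane-1-carboxylic acid (chlorine syn to carboxyl, bromine trans to chlorine) | OC(=O)[C@]1(C(C)(C)C=C)CC[C@](C)(Cl)[C@@H](Br)C1 | intermediate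
11 | (1R,3S,4S)-3-bromo-4-chloro-4-methyl-1-(2-methylbut-3-en-2-yl)cyclohexane-1-carbonyl chloride | ClC(=O)[C@]1(C(C)(C)C=C)CC[C@](C)(Cl)[C@@H](Br)C1 | intermediate
12 | trimethylsilyldiazomethane | C[Si](C)(C)C=[N+]=[N-] | starting material
13 | 1-[(1R,3S,4S)-3-bromo-4-chloro-4-methyl-1-(2-methylbut-3-en-2-yl)cyclohexyl]-2-diazoethan-1-one | [N-]=[N+]=CC(=O)[C@]1(C(C)(C)C=C)CC[C@](C)(Cl)[C@@H](Br)C1 | intermediate
14 | (1S,3R,5R,3'S,4'S)-3'-bromo-4'-chloro-4,4,4'-trimethylspiro[bicyclo[3.1.0]hexane-3,1'-cyclohexan]-2-one (cyclopropane CH2 on the side of the ring-B CH2 adjoining CHBr) | O=C1[C@H]2C[C@H]2C(C)(C)[C@]13CC[C@](C)(Cl)[C@@H](Br)C3 | intermediate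
15 | methylmagnesium bromide | C[Mg]Br | starting material
16 | (1S,2S,3R,5R,3'S,4'S)-3'-bromo-4'-chloro-2,4,4,4'-tetramethylspiro[bicyclo[3.1.0]hexane-3,1'-cyclohexan]-2-ol (hydroxyl syn to the cyclopropane CH2) | C[C@]1(O)[C@H]2C[C@H]2C(C)(C)[C@]13CC[C@](C)(Cl)[C@@H](Br)C3 | intermediate
17 | tertiary 2-methylbicyclo[3.1.0]hex-2-yl (cyclopropylcarbinyl) cation derived from 16 | C[C+]1[C@H]2C[C@H]2C(C)(C)[C@]13CC[C@](C)(Cl)[C@@H](Br)C3 | intermediate (not isolated)
18 | (4R,6S,8S,9S)-4,8-dibromo-9-chloro-1,5,5,9-tetramethylspiro[5.5]undec-1-ene (CNP0126187.2) | CC1=CC[C@@H](Br)C(C)(C)[C@]12CC[C@](C)(Cl)[C@@H](Br)C2 | target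

Total step count: 11
Longest linear sequence: 11 steps (from 1 to 18)

Steps most likely to fail

1. Step 11 (ring expansion). Bromide may be captured at the primary cyclopropane carbon with cleavage of the outer bond, the cation may lose a proton to give dienes, or a methyl group may migrate from the gem-dimethyl carbon as charge builds at the neopentyl position. The fallback uses known reaction types and no cyclopropane; it sets out from diazoketone 13 and comes back at target 18. Aqueous HBr in Et2O at 0 °C should convert 13 into the bromomethyl ketone F1. A bromine-atom-transfer radical cyclisation (CuBr, tris(2-pyridylmethyl)amine, 1,2-dichloroethane, 80 °C) should then close ring A in the 6-endo mode preferred by α-keto radicals whose carbonyl lies inside the forming ring, giving the 4-bromo spiro ketone F2 with the C–Br bond made by bromine transfer to the ring radical. The price is that this configuration is no longer relayed from a cyclopropane, so the C-4 epimers would have to be separated. Tf2O with 2,6-di-tert-butyl-4-methylpyridine should turn F2 into the enol triflate F3 on its only enolisable side without an enolate (which could close back to a cyclopropane by 1,3-elimination), and Negishi methylation (MeZnCl, Pd(PPh3)4, THF) should give 18.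

2. Step 6 (chloride for oxygen at the tertiary carbon). The ion pair may separate before chloride is returned, which would erode the tertiary configuration (the wanted epimer carries the axial methyl group and is the less stable one); elimination of a proton or incomplete cleavage of the carbonyl-bound complex are the other risks. The fallback replaces the acyl–oxygen tether by an ether tether, so that the Lewis acid sits on the very oxygen that leaves; it sets out from aldehyde 6 and comes back at acid 10. NaBH4 in MeOH should reduce 6 to the primary alcohol F4, and N-bromosuccinimide in MeCN should close the bridged bromo ether F5 with the same facial logic as the lactone. BCl3 in CH2Cl2 at −78 °C should cleave the tertiary alkyl–oxygen bond of this ether (a standard, fast ether cleavage) with chloride returned on the same face, giving the bromo chloro alcohol F6. Jones oxidation (CrO3, H2SO4, acetone, 0 °C) should then give 10.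

3. Step 3 (Diels–Alder reaction). The α-tert-alkyl acrolein is very hindered, so the catalysed cycloaddition may be slow and the facial selectivity may fall short of that known for smaller 2-substituted acroleins. The fallback separates ring construction from asymmetric induction; it sets out from 4 and 5 and comes back at acid 7. An achiral Lewis acid (EtAlCl2, 20 mol%, CH2Cl2, −78 to 0 °C) should give the racemic para adduct F7, and Pinnick oxidation as in step 4 the racemic acid F8. Classical resolution by crystallisation of the 1-phenylethylammonium salt F9 (using whichever enantiomer of the amine crystallises with the R acid), followed by acidification, should return 7; the recrystallisation of lactone 8 remains as a second upgrade.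

Further compounds
F1 | step 11 | 2-bromo-1-[(1R,3S,4S)-3-bromo-4-chloro-4-methyl-1-(2-methylbut-3-en-2-yl)cyclohexyl]ethan-1-one | BrCC(=O)[C@]1(C(C)(C)C=C)CC[C@](C)(Cl)[C@@H](Br)C1
F2 | step 11 | (4R,6R,8S,9S)-4,8-dibromo-9-chloro-5,5,9-trimethylspiro[5.5]undecan-1-one | O=C1CC[C@@H](Br)C(C)(C)[C@]12CC[C@](C)(Cl)[C@@H](Br)C2
F3 | step 11 | (4R,6R,8S,9S)-4,8-dibromo-9-chloro-5,5,9-trimethylspiro[5.5]undec-1-en-1-yl trifluoromethanesulfonate | O=S(=O)(OC1=CC[C@@H](Br)C(C)(C)[C@]12CC[C@](C)(Cl)[C@@H](Br)C2)C(F)(F)F
F4 | step 6 | [(1R)-4-methyl-1-(2-methylbut-3-en-2-yl)cyclohex-3-en-1-yl]methanol | OC[C@]1(C(C)(C)C=C)CCC(C)=CC1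
F5 | step 6 | (1S,4R,6S)-6-bromo-1-methyl-4-(2-methylbut-3-en-2-yl)-2-oxabicyclo[2.2.2]octane | C1O[C@@]2(C)CC[C@]1(C(C)(C)C=C)C[C@@H]2Br
F6 | step 6 | [(1R,3S,4S)-3-bromo-4-chloro-4-methyl-1-(2-methylbut-3-en-2-yl)cyclohexyl]methanol | OC[C@]1(C(C)(C)C=C)CC[C@](C)(Cl)[C@@H](Br)C1
F7 | step 3 | racemic 4-methyl-1-(2-methylbut-3-en-2-yl)cyclohex-3-ene-1-carbaldehyde | O=CC1(C(C)(C)C=C)CCC(C)=CC1
F8 | step 3 | racemic 4-methyl-1-(2-methylbut-3-en-2-yl)cyclohex-3-ene-1-carboxylic acid | OC(=O)C1(C(C)(C)C=C)CCC(C)=CC1
F9 | step 3 | 1-phenylethylammonium (R)-4-methyl-1-(2-methylbut-3-en-2-yl)cyclohex-3-ene-1-carboxylate (one enantiomer of the amine, its stereocentre left unspecified in the SMILES) | CC([NH3+])c1ccccc1.[O-]C(=O)[C@]1(C(C)(C)C=C)CCC(C)=CC1
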